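The readings are calculated with made-up constants; noise was put on by code.

In this closed, stirred vessel the solid substrate has to dissolve before it can meet partner, and I take it that protic impurity consumes partner too. You want the quench number, and the autumn run gives it if you read that run as a ladder of rates.

| flask | solid substrate | partner | protic impurity | remark | time |
|---|---|---|---|---|---|
| autumn | 2 M | 2 M | 0.50 M | run made earlier |  |
| flask | 2.0 M | 2.00 M | 1.00 M |  | 2.0 h |
autumn run (percent of the solid substrate charged)

| time / min | solid substrate / % | product / % |
|---|---|---|
| 3.00 | 84.9 | 13.9 |
| 6.00 | 71.4 | 25.7 |
| 10.0 | 55.7 | 41.8 |
| 15.0 | 31.4 | 66.8 |
| 20.0 | 12.7 | 80.2 |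
| 25.0 | 2.0 | 81.5 |

(scatter of a reading: 1 percentage point)
- as a solid, counted per litre of solution: solid substrate
- at the start none of the solid substrate is in solution
- what has only dissolved of solid substrate counts as not reacted
- no earlier run changes the charge of protic impurity; that part of a forecast is a guess
* part of the solid substrate that has turned into other species by 2.0 h (what has only dissolved does not count)
* product at 2.0 h, in percent of the solid substrate charged

Fastest is the reaction in solution: the share neither solid nor product stays near 1.80% at 15.0 min, so I freeze it. Next comes dissolving, and with it product: solid falls 0.0446 min⁻¹ of the charge, on a straight line. Slower still is the quench. Product stops at 81.5%, so I count the other 18.5% of partner as quenched, at 0.0101 min⁻¹, less than product's rate. That leaves 26.0% of the autumn impurity.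

Partner therefore falls roughly straight, and impurity, which I assume decays in proportion to partner, survives as exp(−Q × partner per substrate × product share). From autumn, the quench number is 1.65.

For your flask I take partner as used up, so that product plus quenched partner equals the partner charged. Successive passes through that balance give 63.0%, 67.6%, 66.3% and 66.7%. I commit to that last product, reached near 15.0 min, well inside 120 min. My conversion is the same number, since substrate merely dissolved doesn't count.

The forecast gave 98% and 65%, with the words “Two hours is ample for the substrate to be consumed, unless it ends up stranded in solution once partner runs out”.

The flask gives 69.0% conversion and 69.0% product, with partner, the limiting reagent, at 0% and 31.0% standing as dissolved substrate.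

    dissolved substrate + partner → product (k = 9.90 L mol⁻¹ min⁻¹)
    solid substrate ⇌ dissolved substrate, rate k2*(cs2 - [dissolved substrate]) while solid is left; crystals form when [dissolved substrate] > cs2 (solubility = 0.760 M, k = 0.120 min⁻¹)
    partner + protic impurity → quenched reagent (k = 0.0720 L mol⁻¹ min⁻¹)

With the flask's product, the quench number leaves 32.0% of the impurity, against 38.0% in the flask. In the neighbour charged with 0.80 M of partner, product of 30.8% gives 81.6%, against 82% there.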